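The bond between C1 and C2 of the heptan-3-one chain carries the whole strategy. C1 is benzylic and sits ortho to the 2-OH and para to the 4-OH of the 2,4-dihydroxy-3-methoxyphenyl ring, so it is the exocyclic carbon of a quinone methide; C2 is alpha to the C3 ketone, so it is the nucleophilic carbon of a β-keto acid. The key step is a one-pot three-component coupling: 2-methoxyresorcinol and a methyleneiminium salt give a Mannich base, which expels its amine, and the resulting ortho-quinone methide is trapped by 7-(4-methoxyphenyl)-3-oxoheptanoic acid with loss of CO2. The free-phenol target forms directly, with no protecting group and no redox step.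

Key step: step 3

Assumption: the target contains no stereocentre and no stereogenic double bond, so it is a single achiral compound and the route needs no stereocontrol.

Step 1
Reactants: 1 methyl acetoacetate; 2 1-(3-bromopropyl)-4-methoxybenzene
Product: 5 methyl 7-(4-methoxyphenyl)-3-oxoheptanoate, via dilithium dianion 3 (not isolated), via lithium enolate 4 (not isolated)
Conditions: LDA (2.1 equiv per 1), THF, 0 °C; then 2, 0 °C → rt; cold 1 M HCl quench
Reagents that add atoms: none
Why: Weiler dianion alkylation, in which the doubly deprotonated acetoacetate should react with the primary bromide by SN2 only at its more basic terminal (γ) carbon, leaving the C2 methylene free for the key step.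

Step 2
Reactants: 5 methyl 7-(4-methoxyphenyl)-3-oxoheptanoate
Product: 7 7-(4-methoxyphenyl)-3-oxoheptanoic acid, via sodium carboxylate 6 (not isolated)
Conditions: 1 M aq. NaOH, THF, 0 °C → rt; then 1 M HCl to pH 2 at 0 °C, extraction, concentration below 25 °C
Reagents that add atoms: sodium hydroxide, [Na+].[OH-]
Why: Ester saponification should give the carboxylate, which resists decarboxylation, and cold acidification with low-temperature concentration should deliver the β-keto acid before it loses CO2.

Step 3
Reactants: 7 7-(4-methoxyphenyl)-3-oxoheptanoic acid; 8 2-methoxybenzene-1,3-diol (2-methoxyresorcinol); 9 N,N-dimethylmethyleneiminium iodide (Eschenmoser's salt)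
Product: 13 1-(2,4-dihydroxy-3-methoxyphenyl)-7-(4-methoxyphenyl)heptan-3-one, via Mannich base 10 (not isolated), via ortho-quinone methide 11 (not isolated), via benzylated keto acid 12 (not isolated)
Conditions: 8 (1.2 equiv), 9 (1.0 equiv), Et3N (1.1 equiv), MeCN, N2, 0 °C → rt; then 7 (1.5 equiv), 60 °C
Reagents that add atoms: none
Why: Three-component Mannich/retro-Mannich/decarboxylative Michael cascade: iminium 9 aminomethylates 8 at C4, the ring carbon that is ortho to one hydroxyl and para to the other (C4 and C6 are equivalent, C5 is unactivated), to give Mannich base 10. On warming with acid 7 the protonated amine is expelled with a push from the ortho (or para) oxygen, which gives ortho-quinone methide 11. The enol of the β-keto carboxylate adds through its C2 to the exocyclic methylene of 11 in a conjugate addition driven by rearomatization, and adduct 12 loses CO2 to give 13. The closest known reaction types are the C-benzylation of 1,3-dicarbonyl compounds by phenolic Mannich bases and the decarboxylative Michael addition of β-keto acids to ortho-quinone methides. No ring is closed, and the only stereocentre formed (C2 of 12, racemic) is erased by the decarboxylation. The step needs C2 over C4 selectivity on the ketone chain and monoalkylation, both secured by the carboxyl group that activates one α-carbon only and leaves as CO2 after the first C–C bond, while reversible O-adducts of 11 drain to the irreversible C-adduct and the excess of 8 over 9 limits double aminomethylation.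

Compound list
1 | methyl acetoacetate (methyl 3-oxobutanoate) | COC(=O)CC(C)=O | starting material
2 | 1-(3-bromopropyl)-4-methoxybenzene | COc1ccc(CCCBr)cc1 | starting material
3 | dilithium dianion of methyl acetoacetate | [Li+].[Li+].C=C([O-])C=C([O-])OC | intermediate
4 | lithium enolate of methyl 7-(4-methoxyphenyl)-3-oxoheptanoate | [Li+].COC(=O)C=C([O-])CCCCc1ccc(OC)cc1 | intermediate
5 | methyl 7-(4-methoxyphenyl)-3-oxoheptanoate | COC(=O)CC(=O)CCCCc1ccc(OC)cc1 | intermediate
6 | sodium 7-(4-methoxyphenyl)-3-oxoheptanoate | [Na+].[O-]C(=O)CC(=O)CCCCc1ccc(OC)cc1 | intermediate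
7 | 7-(4-methoxyphenyl)-3-oxoheptanoic acid | OC(=O)CC(=O)CCCCc1ccc(OC)cc1 | intermediate
8 | 2-methoxybenzene-1,3-diol (2-methoxyresorcinol) | COc1c(O)cccc1O | starting material
9 | N,N-dimethylmethyleneiminium iodide (Eschenmoser's salt) | C=[N+](C)C.[I-] | starting material
10 | 4-[(dimethylamino)methyl]-2-methoxybenzene-1,3-diol | CN(C)Cc1ccc(O)c(OC)c1O | intermediate
11 | 3-hydroxy-2-methoxy-6-methylidenecyclohexa-2,4-dien-1-one | C=C1C=CC(O)=C(OC)C1=O | intermediate
12 | 2-[(2,4-dihydroxy-3-methoxyphenyl)methyl]-7-(4-methoxyphenyl)-3-oxoheptanoic acid (racemic) | COc1ccc(CCCCC(=O)C(Cc2ccc(O)c(OC)c2O)C(=O)O)cc1 | intermediate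
13 | 1-(2,4-dihydroxy-3-methoxyphenyl)-7-(4-methoxyphenyl)heptan-3-one | COc1ccc(CCCCC(=O)CCc2ccc(O)c(OC)c2O)cc1 | target

Total step count: 3
Longest linear sequence: 3 (steps 1, 2, 3)

Steps most likely to fail

1. Step 3. The quinone methide may be consumed by electron-rich arenes in the flask (8, 10 or the product) to give diarylmethane oligomers, the phenol may be aminomethylated twice, or acid 7 may lose CO2 before the C–C bond forms. The fallback sets out from 7 and 8 and returns at 13, forming the same C1–C2 bond as a C=C by known aldol chemistry. Acid 7 is heated in toluene to decarboxylate it to 6-(4-methoxyphenyl)hexan-2-one F1. Phenol 8 is formylated at C4 under Vilsmeier–Haack conditions (POCl3, DMF) to 2,4-dihydroxy-3-methoxybenzaldehyde F2, and both hydroxyls are benzylated (BnBr, K2CO3, DMF) to give 2,4-bis(benzyloxy)-3-methoxybenzaldehyde F3. Claisen–Schmidt condensation of F1 with F3 (NaOH, EtOH–H2O, rt), which under base takes place at the methyl group, should give (E)-1-[2,4-bis(benzyloxy)-3-methoxyphenyl]-7-(4-methoxyphenyl)hept-1-en-3-one F4. Hydrogenation (H2, Pd/C, EtOAc) should saturate the alkene and cleave both benzyl ethers in one operation to give 13.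

2. Step 2. The β-keto acid may decarboxylate during acidification or concentration and give the unreactive methyl ketone. The fallback sets out from 5 and returns at 13, keeping the ester as the activating group until after the C–C bond is made. Mannich base 10 is prepared from 8 and 9 (Et3N, MeCN) and isolated. It is heated with keto ester 5 in toluene at reflux, a known C-benzylation of 1,3-dicarbonyl compounds by phenolic Mannich bases, to give methyl 2-[(2,4-dihydroxy-3-methoxyphenyl)methyl]-7-(4-methoxyphenyl)-3-oxoheptanoate F5, which may be present as its cyclic hemiketal. Saponification under nitrogen (aq. NaOH), then acidification and warming to 50 °C, should hydrolyse and decarboxylate F5 to 13.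

3. Step 1. The SN2 reaction of the dianion with the unactivated bromide may be slow and lose out to elimination of HBr from 2 or to proton transfer from the product to the dianion. The fallback sets out from 2 and returns at 5, building the chain by malonic ester synthesis and a Masamune–Brooks homologation. Bromide 2 is alkylated with diethyl malonate (NaOEt, EtOH, reflux) to give diethyl 2-[3-(4-methoxyphenyl)propyl]propanedioate F6. Hydrolysis and thermal decarboxylation (KOH, then H3O+, heat) give 5-(4-methoxyphenyl)pentanoic acid F7. Activation with carbonyldiimidazole in THF gives 1-(1H-imidazol-1-yl)-5-(4-methoxyphenyl)pentan-1-one F8, which is treated with the magnesium salt of monomethyl malonate (potassium methyl malonate, MgCl2, Et3N) to give 5 after decarboxylative work-up.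

Further compounds
F1 | step 3 | 6-(4-methoxyphenyl)hexan-2-one | COc1ccc(CCCCC(C)=O)cc1
F2 | step 3 | 2,4-dihydroxy-3-methoxybenzaldehyde | COc1c(O)ccc(C=O)c1O
F3 | step 3 | 2,4-bis(benzyloxy)-3-methoxybenzaldehyde | COc1c(OCc2ccccc2)ccc(C=O)c1OCc1ccccc1
F4 | step 3 | (E)-1-[2,4-bis(benzyloxy)-3-methoxyphenyl]-7-(4-methoxyphenyl)hept-1-en-3-one | COc1ccc(CCCCC(=O)/C=C/c2ccc(OCc3ccccc3)c(OC)c2OCc2ccccc2)cc1
F5 | step 2 | methyl 2-[(2,4-dihydroxy-3-methoxyphenyl)methyl]-7-(4-methoxyphenyl)-3-oxoheptanoate | COC(=O)C(Cc1ccc(O)c(OC)c1O)C(=O)CCCCc1ccc(OC)cc1
F6 | step 1 | diethyl 2-[3-(4-methoxyphenyl)propyl]propanedioate | CCOC(=O)C(CCCc1ccc(OC)cc1)C(=O)OCC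
F7 | step 1 | 5-(4-methoxyphenyl)pentanoic acid | COc1ccc(CCCCC(=O)O)cc1
F8 | step 1 | 1-(1H-imidazol-1-yl)-5-(4-methoxyphenyl)pentan-1-one | COc1ccc(CCCCC(=O)n2ccnc2)cc1
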